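**Plan**

1. Retrosynthetic cuts, in order: the phenol O–Si bond; the ring bond C3–C4 together with the benzylic C–H and the primary O–H (back to a Z enol acetate and an oxirane); the enol O–acetyl bond; the ether bond O1–C2 (back to an epoxy alcohol and a diazoketone); the oxirane oxygen and the aryl–vinyl carbinol C–C bond on one branch, the acyl–CHN2 bond on the other.
2. Forward: veratraldehyde gives the resolved epoxy alcohol, homovanillic acid gives the diazoketone, the two are joined at O1–C2, and the ketone is enol-acetylated. The oxolane is the only ring made and it arises last, by radical closure of C3–C4, before desilylation.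
3. Enabling feature: C4 carries CH2OH, so an oxygen sits β to C4 (an opened oxirane, hence a β-titanoxy radical at C4). C3 carries an ester oxygen and an aryl-CH2 group, the reduced form of the C=C of the enol acetate of a benzyl ketone, whose aryl terminus steers the radical to C3. Ring oxygen O1 is the 3-oxa tether for a 5-exo closure of ring O1–C2–C3–C4–C5.
4. Stereochemistry: C5 comes from a Sharpless kinetic resolution (D-tartrate). C4 and C3 are set together in the key step under control of C5 (aryl/CH2OH trans, CH2OH/benzyl cis). The oxirane stereocentre is erased at the radical stage.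

Key step: step 7

Remark: oxolane numbering throughout is O1, C2 (ring CH2), C3 (carbon bearing acetoxy and benzyl), C4 (carbon bearing CH2OH), C5 (carbon bearing the 3,4-dimethoxyphenyl group). Diazomethane is taken as an ethereal solution prepared from commercial N-methyl-N-nitroso-p-toluenesulfonamide.

**Route**

Step 1
Reactants: 1 3,4-dimethoxybenzaldehyde; 2 vinylmagnesium bromide
Product: 3 rac-1-(3,4-dimethoxyphenyl)prop-2-en-1-ol
Conditions: CH2=CHMgBr (1.2 equiv), THF, 0 °C; sat. aq. NH4Cl
Reagents that add atoms: vinylmagnesium bromide 2, C=C[Mg]Br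
Why: Grignard 1,2-addition to an aromatic aldehyde; the carbinol stereocentre forms racemic and is resolved in step 2.

Step 2
Reactants: 3 rac-1-(3,4-dimethoxyphenyl)prop-2-en-1-ol
Product: 4 (R)-(3,4-dimethoxyphenyl)[(2S)-oxiran-2-yl]methanol
Conditions: Ti(OiPr)4 (15 mol %), D-(−)-diisopropyl tartrate (18 mol %), t-BuOOH (0.55 equiv), 4 Å molecular sieves, CH2Cl2, −20 °C, run to about half conversion
Reagents that add atoms: tert-butyl hydroperoxide, CC(C)(C)OO
Why: Sharpless kinetic resolution (asymmetric epoxidation of a secondary allylic alcohol): with the D-tartrate the (S)-carbinol should be the fast enantiomer and give the erythro epoxy alcohol, which fixes the future C5 (the descriptor changes to R only through CIP priorities), while (R)-3 is left behind and separated.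

Step 3
Reactants: 5 homovanillic acid
Product: 7 2-[4-(tert-butyldimethylsilyloxy)-3-methoxyphenyl]acetic acid, via bis-silyl derivative 6 (not isolated)
Conditions: TBSCl (2.3 equiv), imidazole (4 equiv), DMF, rt; then AcOH/THF/H2O, rt
Reagents that add atoms: tert-butyldimethylsilyl chloride, CC(C)(C)[Si](C)(C)Cl
Why: Silylation of phenol and acid followed by selective hydrolysis of the far more labile silyl ester; no stereocentre is involved.

Step 4
Reactants: 7 2-[4-(tert-butyldimethylsilyloxy)-3-methoxyphenyl]acetic acid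
Product: 9 1-[4-(tert-butyldimethylsilyloxy)-3-methoxyphenyl]-3-diazopropan-2-one, via acid chloride 8 (not isolated)
Conditions: (COCl)2 (1.3 equiv), DMF (cat.), CH2Cl2, 0 °C to rt, evaporate; CH2N2 (3 equiv), Et2O, 0 °C
Reagents that add atoms: diazomethane, C=[N+]=[N-]; oxalyl chloride, O=C(Cl)C(=O)Cl (chlorine of 8 only)
Why: Acid chloride formation and acylation of diazomethane (first stage of the Arndt–Eistert sequence), a second equivalent of diazomethane taking up the HCl; no stereocentre is involved.

Step 5
Reactants: 4 (R)-(3,4-dimethoxyphenyl)[(2S)-oxiran-2-yl]methanol; 9 1-[4-(tert-butyldimethylsilyloxy)-3-methoxyphenyl]-3-diazopropan-2-one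
Product: 10 1-[4-(tert-butyldimethylsilyloxy)-3-methoxyphenyl]-3-{(R)-(3,4-dimethoxyphenyl)[(2S)-oxiran-2-yl]methoxy}propan-2-one
Conditions: Rh2(OAc)4 (1 mol %), CH2Cl2, rt, 9 (1.5 equiv) added slowly to 4
Reagents that add atoms: none
Why: Rhodium-carbenoid O–H insertion of an α-diazoketone into a secondary alcohol under neutral conditions, which forms the O1–C2 ether without exposing the 2,3-epoxy alcohol to base (no Payne rearrangement) and leaves both stereocentres untouched.

Step 6
Reactants: 10 1-[4-(tert-butyldimethylsilyloxy)-3-methoxyphenyl]-3-{(R)-(3,4-dimethoxyphenyl)[(2S)-oxiran-2-yl]methoxy}propan-2-one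
Product: 11 (1Z)-1-[4-(tert-butyldimethylsilyloxy)-3-methoxyphenyl]-3-{(R)-(3,4-dimethoxyphenyl)[(2S)-oxiran-2-yl]methoxy}prop-1-en-2-yl acetate
Conditions: LiN(SiMe3)2 (1.1 equiv), THF, −78 °C; Ac2O (1.5 equiv), −78 to 0 °C
Reagents that add atoms: acetic anhydride, CC(=O)OC(C)=O
Why: Regioselective deprotonation at the more acidic benzylic α-carbon should give the conjugated Z enolate (aryl cis to oxygen), which the hard acylating agent acetylates on oxygen (enol ester formation from a lithium enolate); the stereocentres are untouched.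

Step 7
Reactants: 11 (1Z)-1-[4-(tert-butyldimethylsilyloxy)-3-methoxyphenyl]-3-{(R)-(3,4-dimethoxyphenyl)[(2S)-oxiran-2-yl]methoxy}prop-1-en-2-yl acetate
Product: 13 (3S,4R,5S)-3-{[4-(tert-butyldimethylsilyloxy)-3-methoxyphenyl]methyl}-5-(3,4-dimethoxyphenyl)-4-(hydroxymethyl)oxolan-3-yl acetate, via chlorotitanocene alkoxide 12 (not isolated)
Conditions: Cp2TiCl2 (2.5 equiv), Mn dust (8 equiv), THF, rt; this Cp2TiCl solution added dropwise to 11 and H2O (10 equiv) in THF, rt; aq. NaH2PO4 work-up
Reagents that add atoms: none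
Why: Proposed new method: Cp2TiCl opens the oxirane of 11 by single-electron transfer at its more substituted C–O bond (Nugent–RajanBabu opening), giving a secondary β-titanoxy radical at the future C4 that adds to the acetoxy-bearing carbon of the Z enol acetate (future C3); the benzylic radical formed is reduced by hydrogen-atom transfer from the Cp2TiCl–water complex, and the titanium alkoxide 12 is hydrolysed on work-up. The closest known reaction type is the Cp2TiCl-mediated epoxide-opening/radical cyclisation of epoxy cinnamyl ethers to 2-aryl-3-(hydroxymethyl)-4-benzyloxolanes; untested is the enol ester as acceptor, attacked at its oxygenated carbon so that the tertiary acetate arrives with the C–C bond. The oxolane closes in the 5-exo-trig mode through the 3-oxa tether O1. C4 is controlled by the C5 stereocentre, whose aryl group sits pseudo-equatorial in the chair-like transition state so that CH2OTi ends up trans to it; C3 is controlled by the same transition state, in which the exocyclic benzylic carbon is pseudo-equatorial (cis to CH2OTi, trans to aryl, as in 1- and 2-substituted hexenyl radical closures) and the acetoxy group takes the pseudo-axial site that faces only the lone pairs of O1. The step needs 5-exo rather than 6-endo attack, which the aryl group on the alkene terminus secures (benzylic radical, hindered endo carbon), and hydrogen transfer to the benzylic radical rather than its capture by titanium, which would expel the β-acetate; water as donor and slow addition of Cp2TiCl secure this.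

Step 8
Reactants: 13 (3S,4R,5S)-3-{[4-(tert-butyldimethylsilyloxy)-3-methoxyphenyl]methyl}-5-(3,4-dimethoxyphenyl)-4-(hydroxymethyl)oxolan-3-yl acetate
Product: 14 (3S,4R,5S)-5-(3,4-dimethoxyphenyl)-3-[(4-hydroxy-3-methoxyphenyl)methyl]-4-(hydroxymethyl)oxolan-3-yl acetate (CNP0310348.1)
Conditions: KHF2 (2.5 equiv), MeOH, rt
Reagents that add atoms: none
Why: Fluoride cleavage of the aryl silyl ether under weakly acidic, non-basic conditions that are selective for phenolic silyl ethers, so the tertiary acetate should neither cleave nor migrate to the primary alcohol; no stereocentre is touched.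

**Compound list**

1 | 3,4-dimethoxybenzaldehyde | COc1ccc(C=O)cc1OC | starting material
2 | vinylmagnesium bromide | C=C[Mg]Br | starting material
3 | rac-1-(3,4-dimethoxyphenyl)prop-2-en-1-ol | COc1ccc(C(O)C=C)cc1OC | intermediate
4 | (R)-(3,4-dimethoxyphenyl)[(2S)-oxiran-2-yl]methanol | O[C@H](c1ccc(OC)c(OC)c1)[C@@H]1CO1 | intermediate
5 | homovanillic acid | COc1cc(CC(=O)O)ccc1O | starting material
6 | tert-butyldimethylsilyl 2-[4-(tert-butyldimethylsilyloxy)-3-methoxyphenyl]acetate | COc1cc(CC(=O)O[Si](C)(C)C(C)(C)C)ccc1O[Si](C)(C)C(C)(C)C | intermediate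
7 | 2-[4-(tert-butyldimethylsilyloxy)-3-methoxyphenyl]acetic acid | COc1cc(CC(=O)O)ccc1O[Si](C)(C)C(C)(C)C | intermediate
8 | 2-[4-(tert-butyldimethylsilyloxy)-3-methoxyphenyl]acetyl chloride | COc1cc(CC(=O)Cl)ccc1O[Si](C)(C)C(C)(C)C | intermediate
9 | 1-[4-(tert-butyldimethylsilyloxy)-3-methoxyphenyl]-3-diazopropan-2-one | COc1cc(CC(=O)C=[N+]=[N-])ccc1O[Si](C)(C)C(C)(C)C | intermediate
10 | 1-[4-(tert-butyldimethylsilyloxy)-3-methoxyphenyl]-3-{(R)-(3,4-dimethoxyphenyl)[(2S)-oxiran-2-yl]methoxy}propan-2-one | COc1cc(CC(=O)CO[C@H](c2ccc(OC)c(OC)c2)[C@@H]2CO2)ccc1O[Si](C)(C)C(C)(C)C | intermediate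
11 | (1Z)-1-[4-(tert-butyldimethylsilyloxy)-3-methoxyphenyl]-3-{(R)-(3,4-dimethoxyphenyl)[(2S)-oxiran-2-yl]methoxy}prop-1-en-2-yl acetate | CC(=O)O/C(=C\c1ccc(O[Si](C)(C)C(C)(C)C)c(OC)c1)CO[C@H](c1ccc(OC)c(OC)c1)[C@@H]1CO1 | intermediate
12 | chlorobis(cyclopentadienyl)titanium alkoxide of 13 (titanium on the primary oxygen) | COc1cc(C[C@@]2(OC(C)=O)CO[C@H](c3ccc(OC)c(OC)c3)[C@H]2CO[Ti](Cl)(C4C=CC=C4)C5C=CC=C5)ccc1O[Si](C)(C)C(C)(C)C | intermediate
13 | (3S,4R,5S)-3-{[4-(tert-butyldimethylsilyloxy)-3-methoxyphenyl]methyl}-5-(3,4-dimethoxyphenyl)-4-(hydroxymethyl)oxolan-3-yl acetate | COc1cc(C[C@@]2(OC(C)=O)CO[C@H](c3ccc(OC)c(OC)c3)[C@H]2CO)ccc1O[Si](C)(C)C(C)(C)C | intermediate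
14 | (3S,4R,5S)-5-(3,4-dimethoxyphenyl)-3-[(4-hydroxy-3-methoxyphenyl)methyl]-4-(hydroxymethyl)oxolan-3-yl acetate (CNP0310348.1) | COc1cc(C[C@@]2(OC(C)=O)CO[C@H](c3ccc(OC)c(OC)c3)[C@H]2CO)ccc1O | target

**Step count and risks**

Total steps: 8. Longest linear sequence: 6 steps (steps 1, 2, 5, 6, 7, 8 from 1; equally steps 3, 4, 5, 6, 7, 8 from 5).

Steps most likely to fail:

Step 7 (proposed new method). The first radical may be reduced or captured by titanium (deoxygenation of the oxirane) before the slower closure onto a fully substituted alkene carbon. The benzylic radical may be captured by titanium with loss of the β-acetate. Facial selectivity at C3 may be poor. The fallback uses known chemistry, sets out from 10 and comes back at 14. Ketone 10 is treated with anhydrous Cp2TiCl (Cp2TiCl2, Mn dust, THF, rt). The same β-titanoxy radical then adds 5-exo to the ketone carbonyl and the alkoxy radical is reduced by a second equivalent of trivalent titanium, a known reductive epoxide–ketone cyclisation. This should give (3S,4R,5S)-3-{[4-(tert-butyldimethylsilyloxy)-3-methoxyphenyl]methyl}-5-(3,4-dimethoxyphenyl)-4-(hydroxymethyl)oxolan-3-ol F1, the two bulky titanium alkoxides being expected to end up trans. Silylation of the primary alcohol (TBSCl, imidazole, CH2Cl2, 0 °C) gives (3S,4R,5S)-4-[(tert-butyldimethylsilyloxy)methyl]-3-{[4-(tert-butyldimethylsilyloxy)-3-methoxyphenyl]methyl}-5-(3,4-dimethoxyphenyl)oxolan-3-ol F2. Acetylation of the tertiary alcohol (Ac2O, Et3N, DMAP, CH2Cl2, 40 °C) gives (3S,4R,5S)-4-[(tert-butyldimethylsilyloxy)methyl]-3-{[4-(tert-butyldimethylsilyloxy)-3-methoxyphenyl]methyl}-5-(3,4-dimethoxyphenyl)oxolan-3-yl acetate F3. Removal of both silyl groups (Bu4NF/AcOH 1:1, THF, 0 °C) gives 14.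

Step 5. The carbenoid may be consumed by attack on its own electron-rich arene or by dimerisation faster than it inserts into the hindered secondary O–H bond. The fallback sets out from 9 and comes back at 10. Diazoketone 9 is converted with HBr (33 % in AcOH, 1.05 equiv, Et2O, −10 °C) into 1-bromo-3-[4-(tert-butyldimethylsilyloxy)-3-methoxyphenyl]propan-2-one F4. Alcohol 4 is then alkylated with F4 under non-basic, silver-assisted SN2 conditions (Ag2O, 4 Å molecular sieves, CH2Cl2, dark, rt) to give 10 without a carbenoid.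

Step 2. The kinetic resolution of the electron-rich aryl vinyl carbinol may be slow or poorly selective, and the benzylic epoxy alcohol may be opened by the Lewis-acidic titanium alkoxide. The fallback sets out from 3 and comes back at 4. Immobilised Candida antarctica lipase B with vinyl acetate (MTBE, 30 °C) should acylate the R enantiomer to (R)-1-(3,4-dimethoxyphenyl)prop-2-en-1-yl acetate F5 and leave (S)-1-(3,4-dimethoxyphenyl)prop-2-en-1-ol F6. Hydroxyl-directed epoxidation of F6 (VO(acac)2 cat., t-BuOOH, CH2Cl2, 0 °C) should give 4 together with its threo epimer (R)-(3,4-dimethoxyphenyl)[(2R)-oxiran-2-yl]methanol F7, from which 4 is separated by chromatography.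

Further compounds
F1 | step 7 | (3S,4R,5S)-3-{[4-(tert-butyldimethylsilyloxy)-3-methoxyphenyl]methyl}-5-(3,4-dimethoxyphenyl)-4-(hydroxymethyl)oxolan-3-ol | COc1cc(C[C@@]2(O)CO[C@H](c3ccc(OC)c(OC)c3)[C@H]2CO)ccc1O[Si](C)(C)C(C)(C)C
F2 | step 7 | (3S,4R,5S)-4-[(tert-butyldimethylsilyloxy)methyl]-3-{[4-(tert-butyldimethylsilyloxy)-3-methoxyphenyl]methyl}-5-(3,4-dimethoxyphenyl)oxolan-3-ol | COc1cc(C[C@@]2(O)CO[C@H](c3ccc(OC)c(OC)c3)[C@H]2CO[Si](C)(C)C(C)(C)C)ccc1O[Si](C)(C)C(C)(C)C
F3 | step 7 | (3S,4R,5S)-4-[(tert-butyldimethylsilyloxy)methyl]-3-{[4-(tert-butyldimethylsilyloxy)-3-methoxyphenyl]methyl}-5-(3,4-dimethoxyphenyl)oxolan-3-yl acetate | COc1cc(C[C@@]2(OC(C)=O)CO[C@H](c3ccc(OC)c(OC)c3)[C@H]2CO[Si](C)(C)C(C)(C)C)ccc1O[Si](C)(C)C(C)(C)C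
F4 | step 5 | 1-bromo-3-[4-(tert-butyldimethylsilyloxy)-3-methoxyphenyl]propan-2-one | COc1cc(CC(=O)CBr)ccc1O[Si](C)(C)C(C)(C)C
F5 | step 2 | (R)-1-(3,4-dimethoxyphenyl)prop-2-en-1-yl acetate | CC(=O)O[C@@H](c1ccc(OC)c(OC)c1)C=C
F6 | step 2 | (S)-1-(3,4-dimethoxyphenyl)prop-2-en-1-ol | O[C@H](c1ccc(OC)c(OC)c1)C=C
F7 | step 2 | (R)-(3,4-dimethoxyphenyl)[(2R)-oxiran-2-yl]methanol | O[C@H](c1ccc(OC)c(OC)c1)[C@H]1CO1
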